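The runs are calculated on assumed constants; scatter was added.

Reckon the end of the midnight flask from the ratio of its two products, and leave the clock aside.

| setting | midnight | winter | flask |
|---|---|---|---|
| solid monomer | 43 mM | 43 mM | 43 mM |
| protic impurity | 12.9 mM | 12.9 mM | 12.9 mM |
| initiator | 1.1 mM | 2.2 mM | 1.1 mM |
| remark | the very flask that is asked about, followed so far | run made earlier |  |
| time |  |  | 40 min |

| run | time / min | quenched substrate / % | monomer in chains / % |
|---|---|---|---|
| midnight | 1.00 | 0.3 | 1.2 |
| midnight | 1.33 | 0.2 | 0.7 |
| midnight | 2.00 | 0.6 | 2.7 |
| midnight | 3.00 | 1.2 | 4.8 |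
| midnight | 5.00 | 2.5 | 11.6 |
| midnight | 8.00 | 4.7 | 23.8 |
| midnight | 12.0 | 7.7 | 42.8 |
| winter | 2.00 | 0.6 | 3.1 |
| winter | 6.00 | 2.8 | 20.4 |
| winter | 12.0 | 7.0 | 53.4 |
| winter | 15.0 | 8.4 | 68.4 |
| winter | 25.0 | 11.0 | 85.7 |
| winter | 30.0 | 10.3 | 88.1 |
| winter | 40.0 | 10.7 | 89.3 |

(readings scatter by 0.3 percentage points)

- amount of quenched substrate in percent of the solid monomer charged, at 4.0 min, 15 min and 40 min

- given per volume of solution although it is solid: solid monomer
- at the start none of the solid monomer is in solution

Take the protic impurity, charged at 30.0% of the solid monomer, as spent one to one with the quenched substrate, and replace its falling curve by the mean between charge and reading. Quenched substrate over monomer in chains times that mean impurity, as fractions of the charge, then gives 0.688 in the midnight run at 12.0 min: the quench coefficient, a selectivity factor.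

The time asked enters through one condition. Drawn straight on at the pace of the last midnight readings, 0.0520 min⁻¹, the line of conversion reaches the full charge near 21.5 min, an estimate earlier than 40 min, and the winter products sum to 100% at 40.0 min, so the midnight products are taken to sum to one. A scatter-sized error shifts the coefficient by 3.90% through the quenched substrate, more than the 0.701% through the chains. The initiator charge counts more: the winter run, with twice the initiator, gives a lower 0.486, so the midnight coefficient is the one to use.

This reckoning, which offers nothing for the earlier times, gives 13.7% at 40 min. Following the curve instead of its mean gives 13.5%, a shift smaller than the scatter. The forecast, holding that “Impurity starts at 30% of charge and is consumed 1:1”, gave 1.75%, 9.6% and 13.4%, the last 0.30 percentage points below this reckoning.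

The midnight flask gives 1.65%, 10.0% and 13.9%, so the forecast stands within the tolerance.

    free monomer + initiating radical → growing radical + monomer in chains (k = 4.14 × 10⁶ M⁻¹ s⁻¹)
    free monomer + growing radical → monomer in chains + growing radical, rate k2*[growing radical]*[free monomer] (k = 67200 M⁻¹ s⁻¹)
    protic impurity + free monomer → quenched substrate (k = 0.0515 M⁻¹ s⁻¹)
    initiator → 2 initiating radical (k = 1.61 × 10⁻⁴ s⁻¹)
    2 growing radical → dead chain (k = 8.00 × 10⁷ M⁻¹ s⁻¹)
    solid monomer ⇌ free monomer, rate k6*(cs6 - [free monomer]) while solid is left; crystals form when [free monomer] > cs6 (solubility = 30.0 mM, k = 0.00251 s⁻¹)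
    free monomer ⇌ dormant form (K = 0.535, k = 0.0138 s⁻¹)

At 5.90 min free monomer goes into chains 5.1 times as fast as into quenched substrate, a ratio of two uses of the same free monomer, beside 4.84 from the quench coefficient with the impurity as charged. With half the solid monomer and all other amounts as they are, the coefficient, taken to halve with the charge, and the impurity fraction, now doubled, reckon 15.3%, and that flask stands at 15.4%.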